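Late in these flasks, what repays watching is the slow tail of complex with one exchanged, and I take the end of larch for a point on that tail.

| flask | starting complex | incoming ligand | leaving ligand | remark | time |
|---|---|---|---|---|---|
| Tuesday's | 0.12 M | 0.080 M | 0.24 M | run made earlier |  |
| Thursday's | 0.12 M | 0.34 M | 0.24 M | run made earlier |  |
| larch | 0.12 M | 0.144 M | 0.240 M |  | 2.0 d |
| birch | 0.12 M | 0.480 M | 0.240 M |  | 2.0 d |

- Tuesday's (time / h: complex with one exchanged / %, complex with three exchanged / %): 10.0: 12.1, 0.5; 20.0: 11.0, 1.2; 30.0: 8.5, 0.3; 40.0: 6.7, 0.6; 50.0: 5.1, 0
- Thursday's (time / h: complex with one exchanged / %, complex with three exchanged / %): 4.00: 15.9, 7.7; 12.0: 10.6, 10.2; 20.0: 7.6, 9.6; 30.0: 8.4, 8.5; 50.0: 6.3, 7.0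

(readings scatter by 1 percentage point)

- percentages count the starting complex that a species holds: one side product counts as two
- steps that have been proposed: complex with three exchanged + incoming ligand <-> leaving ligand + complex with four exchanged; complex with one exchanged + incoming ligand <-> leaving ligand + complex with two exchanged; complex with two exchanged + incoming ligand <-> leaving ligand + complex with three exchanged; starting complex + incoming ligand <-> leaving ligand + complex with one exchanged; starting complex + complex with two exchanged -> side product

* which of these holds the largest part of the starting complex at the end of larch (complex with two exchanged / complex with three exchanged / starting complex / complex with one exchanged / complex with four exchanged)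
* which of these holds the largest part of the starting complex at the end of birch (complex with two exchanged / complex with three exchanged / starting complex / complex with one exchanged / complex with four exchanged)
* final complex with one exchanged in larch, as a percentage of the starting complex charged

Which input must I know well for that point? Incoming ligand seems to matter little: its charge rises 4.25-fold from Tuesday's run to Thursday's, yet the last readings differ by 1.2 percentage points, against a scatter of 1 point per reading. Time matters more: Tuesday's run loses 7 points between 10.0 h and 50.0 h, more than that difference. Starting complex and leaving ligand were charged alike in both runs, so the readings cannot rank them.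

For the number itself I read the tail as second order, a pool draining through the proposed step to side product, a reaction between two of its own members. The reciprocal of the fraction held as complex with one exchanged should then climb evenly. On the readings, with their scatter, it climbs 0.284 h⁻¹ in Tuesday's run and 0.169 h⁻¹ in Thursday's. Their mean, 0.227 h⁻¹, is my tail slope. Starting from the mean last reading, 5.70%, and stepping back to 2.0 d, I reckon 5.85% for larch.

The forecast says 7%, above mine. It names starting complex as the largest in larch and complex with four exchanged in birch, holding that “exchange equilibrates within hours”.

Complex with one exchanged in larch ends at 6.67%. Among the five complexes asked about, starting complex holds most in larch, at 26.2%, and complex with four exchanged holds most in birch, at 28.6%.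

    complex with three exchanged + incoming ligand ⇌ leaving ligand + complex with four exchanged (K = 5.40, k = 2.00 × 10⁻⁴ M⁻¹ s⁻¹)
    complex with one exchanged + incoming ligand ⇌ leaving ligand + complex with two exchanged (K = 2.40, k = 8.30 × 10⁻⁴ M⁻¹ s⁻¹)
    complex with two exchanged + incoming ligand ⇌ leaving ligand + complex with three exchanged (K = 4.80, k = 3.50 × 10⁻⁴ M⁻¹ s⁻¹)
    starting complex + incoming ligand ⇌ leaving ligand + complex with one exchanged (K = 2.10, k = 1.80 × 10⁻⁴ M⁻¹ s⁻¹)
    starting complex + complex with two exchanged → side product (k = 0.00110 M⁻¹ s⁻¹)

In larch, the half-life of complex with one exchanged by the forward rate of its step to complex with two exchanged alone, the other concentrations as charged, is 0.067 d, short against 2.0 d. The reciprocal of its fraction in larch climbs 0.224 h⁻¹ between 1.00 d and 2.00 d, close to the tail slope. Carried with 0.227 h⁻¹ to larch left until 8.00 d, the tail slope gives 2.10%, and that flask stands at 2.38%.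

(The readings were generated by integration for an exercise; noise was put on by code.)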